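**Retrosynthetic overview** (ring atoms: C1 = C=O, C2, C3 = C–OMe, C4 = ketal carbon, C5, C6 = C–allyl)
1. Last disconnection: C4–OMe, made by axial methanol capture of the C4 aryloxy-oxocarbenium ion released from a C4 sulfone.
2. Key disconnection: C3–C4 (ring closure) together with C5–C6, an anionic [4+2] annulation of a C6–C1–C2–C3 ketene-acetal ketone enolate with a C4=C5 unit, an enantiopure 1-aryloxyvinyl p-tolyl sulfoxide.
3. Enabling feature: in the cyclohexenone ring the ketal carbon C4 is bonded to C3, the OMe-bearing β-carbon of the vinylogous ester C1(=O)–C2=C3(OMe). Both are electrophilic carbons, so C4 is polarity-reversed as a sulfinyl carbanion (sulfur later leaves as sulfinate) and C3 is offered as a ketene-acetal carbon that keeps one OMe.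
4. Fragments: the vinyl sulfoxide from 3,4-dimethoxyphenol (O-allylation, Claisen, S–CH2–O ether, asymmetric S-oxidation, methylenation); the ketone from pent-4-enoyl chloride and 1,1-dimethoxyethene.
5. Ring order: the arene is bought; the only ring formed is the six-membered carbocycle (step 7). Stereochemical relay: sulfur → C4 → C6 → final C4.

Key step: step 7

Assumption (remark on the chemistry): the trans preference of the C6 allyl group relative to the sulfur substituent in step 7 is taken as drawn; the sulfoxide enantiomer (either is available through the diethyl tartrate in step 4) is chosen so that 1,2-induction delivers the drawn configuration at C4.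

Step 1
Reactants: 1 3,4-dimethoxyphenol
Product: 2 4-(allyloxy)-1,2-dimethoxybenzene
Conditions: allyl bromide, K2CO3, acetone, reflux
Reagents that add atoms: allyl bromide, C=CCBr
Why: Williamson O-alkylation (SN2) of the phenoxide; no stereocentre is formed.

Step 2
Reactants: 2 4-(allyloxy)-1,2-dimethoxybenzene
Product: 3 2-allyl-4,5-dimethoxyphenol
Conditions: N,N-diethylaniline, 190 °C
Reagents that add atoms: none
Why: Aromatic Claisen rearrangement ([3,3] shift, then tautomerisation) should deliver the allyl group to the ortho position that is not flanked by a methoxy group.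

Step 3
Reactants: 3 2-allyl-4,5-dimethoxyphenol, 4 chloromethyl p-tolyl sulfide
Product: 5 1-allyl-4,5-dimethoxy-2-[(p-tolylsulfanyl)methoxy]benzene
Conditions: K2CO3, NaI (cat.), DMF, 50 °C
Reagents that add atoms: none
Why: SN2 O-alkylation of the phenoxide by the highly reactive α-chloro sulfide gives the O,S-acetal that carries the future C4.

Step 4
Reactants: 5 1-allyl-4,5-dimethoxy-2-[(p-tolylsulfanyl)methoxy]benzene
Product: 6 1-allyl-4,5-dimethoxy-2-[(p-tolylsulfinyl)methoxy]benzene
Conditions: Ti(OiPr)4 (0.5 equiv), diethyl tartrate (1 equiv; the enantiomer that delivers the sulfur configuration needed in step 7), H2O (0.5 equiv), cumene hydroperoxide, CH2Cl2, −20 °C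
Reagents that add atoms: cumene hydroperoxide, CC(C)(OO)c1ccccc1
Why: Kagan–Modena asymmetric sulfoxidation: with p-tolyl as the large group the titanium–tartrate peroxo complex should give the required sulfoxide enantiomer without attacking the isolated alkene or the arene; enantiomeric purity can be raised by crystallisation.

Step 5
Reactants: 6 1-allyl-4,5-dimethoxy-2-[(p-tolylsulfinyl)methoxy]benzene
Product: 9 1-allyl-4,5-dimethoxy-2-{[1-(p-tolylsulfinyl)vinyl]oxy}benzene, via Mannich base 7 (not isolated), via trimethylammonium iodide 8 (not isolated)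
Conditions: LiN(iPr)2, THF, −78 °C; CH2=N(CH3)2+ I−, −78 → 0 °C; CH3I, rt, evaporate; KOC(CH3)3, THF, −40 °C
Reagents that add atoms: N,N-dimethylmethyleneiminium iodide (Eschenmoser's salt), C=[N+](C)C.[I-]
Why: Mannich reaction of the α-sulfinyl carbanion, N-methylation and base-induced elimination of trimethylamine (α-methylenation) should give the ketene O,S-acetal S-oxide; sulfur is untouched and the transient carbon stereocentre of 7 and 8 is lost in the elimination.

Step 6
Reactants: 10 pent-4-enoyl chloride, 11 1,1-dimethoxyethene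
Product: 12 1,1-dimethoxyhepta-1,6-dien-3-one
Conditions: 11 (2.2 equiv), Et2O, 0 °C → rt
Reagents that add atoms: none
Why: C-acylation of the ketene acetal by the acid chloride and loss of HCl gives the α-oxo ketene acetal; the second equivalent of 11 takes up HCl, so no amine is present that could convert the acid chloride into a ketene.

Step 7
Reactants: 12 1,1-dimethoxyhepta-1,6-dien-3-one, 9 1-allyl-4,5-dimethoxy-2-{[1-(p-tolylsulfinyl)vinyl]oxy}benzene
Product: 15 (4S,6S)-6-allyl-4-(2-allyl-4,5-dimethoxyphenoxy)-3-methoxy-4-(p-tolylsulfinyl)cyclohex-2-en-1-one, via lithium dienolate 13 (not isolated), via open-chain sulfinyl carbanion 14 (not isolated)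
Conditions: 12, LiN(iPr)2, THF, −78 °C; then 9 of the enantiomeric series that gives (4S,6S)-15, −78 → 0 °C; aq NH4Cl
Reagents that add atoms: none
Why: The kinetic dienolate 13 (C6 is the only enolisable carbon of 12) adds through C6 to the CH2 terminus (C5) of the ketene O,S-acetal S-oxide 9, the conjugate-addition mode known for enolates and ketene dithioacetal monoxides, and so creates the α-aryloxy-α-sulfinyl carbanion 14 in which the future ketal carbon C4 is polarity-reversed. The carbanion then closes the cyclohexenone ring by 6-endo-trig attack on C3, the ketene-acetal β-carbon of the enone, with loss of methoxide (nucleophilic vinylic substitution), so the ring-closing C3–C4 bond joins two carbons that are both electrophilic in the product; the whole is a Michael-initiated ring closure (formal anionic [4+2] annulation). C4 is set by 1,2-induction from the sulfur stereocentre in a lithium-bridged transition state (sulfinyl oxygen and C1 carbonyl on lithium, p-tolyl turned away from C3), and because the two C4 epimers are diastereomers a minor one can be removed by chromatography. C6 is epimerisable (α to C1) and should settle, under the lithium methoxide released in the closure, with the allyl group pseudoequatorial and trans to the pseudoaxial sulfinyl group, which avoids allylic strain with the C3 methoxy group. The selectivity needed is bond formation at C5 before anything happens at C3, and closure at C3 instead of at the C1 carbonyl: the first is secured because the carbanion only exists once the C5–C6 bond has formed, the second because attack at C1 would give a four-membered ring.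

Step 8
Reactants: 15 (4S,6S)-6-allyl-4-(2-allyl-4,5-dimethoxyphenoxy)-3-methoxy-4-(p-tolylsulfinyl)cyclohex-2-en-1-one
Product: 16 (4S,6S)-6-allyl-4-(2-allyl-4,5-dimethoxyphenoxy)-3-methoxy-4-(p-tolylsulfonyl)cyclohex-2-en-1-one
Conditions: 30% H2O2, (NH4)6Mo7O24·4H2O (cat.), EtOH, 0 °C → rt
Reagents that add atoms: hydrogen peroxide, OO
Why: Peroxomolybdate-catalysed oxidation should convert the sulfoxide into the sulfone (the leaving group for step 9) much faster than it epoxidises the monosubstituted alkenes or the acceptor-substituted enol ether; C4 and C6 are not touched.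

Step 9
Reactants: 16 (4S,6S)-6-allyl-4-(2-allyl-4,5-dimethoxyphenoxy)-3-methoxy-4-(p-tolylsulfonyl)cyclohex-2-en-1-one
Product: 17 (4R,6S)-6-allyl-4-(2-allyl-4,5-dimethoxyphenoxy)-3,4-dimethoxycyclohex-2-en-1-one
Conditions: MgBr2·OEt2, CH3OH (10 equiv), NaHCO3, THF, −20 → 0 °C
Reagents that add atoms: methanol, CO
Why: Lewis-acid-assisted ionisation of the α-aryloxy sulfone (exchange of an anomeric-type sulfone for an alkoxy group) gives the C4 aryloxy-oxocarbenium ion, which methanol should capture axially (chair-like transition state) on the face trans to the pseudoequatorial C6 allyl group, i.e. with overall retention, setting (4R); buffer and excess methanol are there to outrun loss of a C5 proton, which would aromatise the ring.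

**Compound list**
1 | 3,4-dimethoxyphenol | COc1ccc(O)cc1OC | starting material
2 | 4-(allyloxy)-1,2-dimethoxybenzene | C=CCOc1ccc(OC)c(OC)c1 | intermediate
3 | 2-allyl-4,5-dimethoxyphenol | C=CCc1cc(OC)c(OC)cc1O | intermediate
4 | chloromethyl p-tolyl sulfide | Cc1ccc(SCCl)cc1 | starting material
5 | 1-allyl-4,5-dimethoxy-2-[(p-tolylsulfanyl)methoxy]benzene | C=CCc1cc(OC)c(OC)cc1OCSc1ccc(C)cc1 | intermediate
6 | 1-allyl-4,5-dimethoxy-2-[(p-tolylsulfinyl)methoxy]benzene (one enantiomer; sulfur stereocentre left unspecified in the SMILES of 6–9, 14, 15, F2 and F3) | C=CCc1cc(OC)c(OC)cc1OCS(=O)c1ccc(C)cc1 | intermediate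
7 | 2-(2-allyl-4,5-dimethoxyphenoxy)-N,N-dimethyl-2-(p-tolylsulfinyl)ethanamine (both epimers at C2) | C=CCc1cc(OC)c(OC)cc1OC(CN(C)C)S(=O)c1ccc(C)cc1 | intermediate
8 | 2-(2-allyl-4,5-dimethoxyphenoxy)-N,N,N-trimethyl-2-(p-tolylsulfinyl)ethanaminium iodide (both epimers at C2) | C=CCc1cc(OC)c(OC)cc1OC(C[N+](C)(C)C)S(=O)c1ccc(C)cc1.[I-] | intermediate
9 | 1-allyl-4,5-dimethoxy-2-{[1-(p-tolylsulfinyl)vinyl]oxy}benzene | C=CCc1cc(OC)c(OC)cc1OC(=C)S(=O)c1ccc(C)cc1 | intermediate
10 | pent-4-enoyl chloride | C=CCCC(=O)Cl | starting material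
11 | 1,1-dimethoxyethene | C=C(OC)OC | starting material
12 | 1,1-dimethoxyhepta-1,6-dien-3-one | COC(OC)=CC(=O)CCC=C | intermediate
13 | lithium 1,1-dimethoxyhepta-1,3,6-trien-3-olate | [Li+].COC(OC)=CC([O-])=CCC=C | intermediate
14 | lithium 3-allyl-1-(2-allyl-4,5-dimethoxyphenoxy)-6,6-dimethoxy-4-oxo-1-(p-tolylsulfinyl)hex-5-en-1-ide (both epimers at C3) | [Li+].COC(OC)=CC(=O)C(CC=C)C[C-](Oc1cc(OC)c(OC)cc1CC=C)S(=O)c1ccc(C)cc1 | intermediate
15 | (4S,6S)-6-allyl-4-(2-allyl-4,5-dimethoxyphenoxy)-3-methoxy-4-(p-tolylsulfinyl)cyclohex-2-en-1-one | C=CCc1cc(OC)c(OC)cc1O[C@]1(S(=O)c2ccc(C)cc2)C[C@H](CC=C)C(=O)C=C1OC | intermediate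
16 | (4S,6S)-6-allyl-4-(2-allyl-4,5-dimethoxyphenoxy)-3-methoxy-4-(p-tolylsulfonyl)cyclohex-2-en-1-one | C=CCc1cc(OC)c(OC)cc1O[C@]1(S(=O)(=O)c2ccc(C)cc2)C[C@H](CC=C)C(=O)C=C1OC | intermediate
17 | (4R,6S)-6-allyl-4-(2-allyl-4,5-dimethoxyphenoxy)-3,4-dimethoxycyclohex-2-en-1-one | C=CCc1cc(OC)c(OC)cc1O[C@]1(OC)C[C@H](CC=C)C(=O)C=C1OC | target

**Step count and risks**
Total step count: 9. Longest linear sequence: 8 steps (1, 2, 3, 4, 5, 7, 8, 9); step 6 runs in parallel.

Most likely to fail:

1. Step 7. The conjugate addition may be slow because the aryloxy group makes the vinyl sulfoxide a donor-substituted acceptor. The sulfinyl carbanion may be quenched by proton transfer from C6–H before it closes onto the hindered, doubly oxygenated C3. Facial selectivity at C4 and the C6 equilibrium may be poor, which would erode the stereochemical relay. Fallback (the sulfoxide carbon is the nucleophile from the start and the allyl group comes last): it sets out from the enantiomer of 6 that gives (4S)-F3. The lithiated sulfoxide (LiN(iPr)2, THF, −78 °C) is added to the vinyl ketone terminus of 1,1-dimethoxypenta-1,4-dien-3-one F1 (from acryloyl chloride and 11 as in step 6) to give the open-chain ketone 5-(2-allyl-4,5-dimethoxyphenoxy)-1,1-dimethoxy-5-(p-tolylsulfinyl)pent-1-en-3-one F2. F2 is closed by the same C3–C4 addition–elimination under equilibrating LiOCH3 in THF–CH3OH to the allyl-free enone (S)-4-(2-allyl-4,5-dimethoxyphenoxy)-3-methoxy-4-(p-tolylsulfinyl)cyclohex-2-en-1-one F3 (C4 epimers separated). F3 is oxidised as in step 8 to the sulfone (S)-4-(2-allyl-4,5-dimethoxyphenoxy)-3-methoxy-4-(p-tolylsulfonyl)cyclohex-2-en-1-one F4. Kinetic α'-allylation of F4 (LiN(iPr)2, allyl bromide, THF, −78 °C; attack anti to the pseudoaxial sulfonyl group) returns to the route at 16.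

2. Step 9. Ionisation may be too slow at a C4 that is stabilised only by an aryloxy group and flanked by the acceptor-substituted alkene. The oxocarbenium ion may lose a C5 proton, with irreversible aromatisation, or be captured with incomplete facial selectivity. Fallback (oxidative γ-methoxylation instead of substitution): it sets out from 16. Reductive removal of the sulfonyl group (SmI2, THF–CH3OH, −78 °C) gives (6S)-6-allyl-4-(2-allyl-4,5-dimethoxyphenoxy)-3-methoxycyclohex-2-en-1-one F5 (C4 epimers). Soft enolisation towards C4 (tert-butyldimethylsilyl triflate, Et3N, CH2Cl2, 0 °C) gives the extended dienol ether tert-butyl{[(6S)-6-allyl-4-(2-allyl-4,5-dimethoxyphenoxy)-3-methoxycyclohexa-1,3-dien-1-yl]oxy}dimethylsilane F6. Oxidation with PhI(OAc)2 (a trivalent-iodine oxidant) in CH3OH with NaHCO3 at −40 °C should deliver methanol to C4 trans to the C6 allyl group and regenerate the enone, arriving at 17.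

3. Step 4. Enantioselectivity may be modest, because the aryloxymethyl group is not a small substituent in the titanium–tartrate model, and over-oxidation to the sulfone is possible. Fallback (Andersen sulfoxide synthesis, substitution at sulfur with inversion): it sets out from 3. O-alkylation with ICH2Sn(C4H9)3 (K2CO3, DMF) gives tributyl[(2-allyl-4,5-dimethoxyphenoxy)methyl]stannane F7. Tin–lithium exchange (n-C4H9Li, THF, −78 °C) and addition of the aryloxymethyllithium to diastereomerically pure menthyl p-toluenesulfinate of the appropriate hand should give enantiopure sulfoxide, returning to the route at 6.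

**Further compounds**
F1 | step 7 | 1,1-dimethoxypenta-1,4-dien-3-one | COC(OC)=CC(=O)C=C
F2 | step 7 | 5-(2-allyl-4,5-dimethoxyphenoxy)-1,1-dimethoxy-5-(p-tolylsulfinyl)pent-1-en-3-one (both epimers at C5) | COC(OC)=CC(=O)CCC(Oc1cc(OC)c(OC)cc1CC=C)S(=O)c1ccc(C)cc1
F3 | step 7 | (S)-4-(2-allyl-4,5-dimethoxyphenoxy)-3-methoxy-4-(p-tolylsulfinyl)cyclohex-2-en-1-one | C=CCc1cc(OC)c(OC)cc1O[C@]1(S(=O)c2ccc(C)cc2)CCC(=O)C=C1OC
F4 | step 7 | (S)-4-(2-allyl-4,5-dimethoxyphenoxy)-3-methoxy-4-(p-tolylsulfonyl)cyclohex-2-en-1-one | C=CCc1cc(OC)c(OC)cc1O[C@]1(S(=O)(=O)c2ccc(C)cc2)CCC(=O)C=C1OC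
F5 | step 9 | (6S)-6-allyl-4-(2-allyl-4,5-dimethoxyphenoxy)-3-methoxycyclohex-2-en-1-one (both epimers at C4) | C=CCc1cc(OC)c(OC)cc1OC1C[C@H](CC=C)C(=O)C=C1OC
F6 | step 9 | tert-butyl{[(6S)-6-allyl-4-(2-allyl-4,5-dimethoxyphenoxy)-3-methoxycyclohexa-1,3-dien-1-yl]oxy}dimethylsilane | C=CCc1cc(OC)c(OC)cc1OC1=C(OC)C=C(O[Si](C)(C)C(C)(C)C)[C@@H](CC=C)C1
F7 | step 4 | tributyl[(2-allyl-4,5-dimethoxyphenoxy)methyl]stannane | C=CCc1cc(OC)c(OC)cc1OC[Sn](CCCC)(CCCC)CCCC
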